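The cyclohexene ring (C1–C6, shikimate numbering) carries the ester carbon C7 on C1 and an oxygen on C3, so C7–C1–C2–C3 is a latent 1,4-dicarbonyl array whose central C1–C2 bond links two α-carbons. The ring is therefore cut at C1–C2. The precursor is an open-chain keto ester: C4 and C5 come from D-tartrate as silyl ethers, a methyl ketone (C2, C3) sits at one end and a propanoate arm (C6, C1, C7) at the other. Double deprotonation and one oxidation join the two enolate carbons and close the only carbocycle in a single operation; dehydrogenation, C3 reduction and ordered acylation of O5, O3 and O4 follow.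

Key step: step 5

Remark: shikimate numbering is used for all ring compounds; C7 is carried as a tert-butyl ester up to step 8, so that the tartrate-derived methyl ester can be converted into the methyl ketone in its presence and Claisen pathways are closed in step 5.

Step 1
Reactants: 1 dimethyl D-tartrate
Product: 2 dimethyl (2S,3S)-2,3-bis(tert-butyldimethylsilyloxy)butanedioate
Conditions: TBSOTf (2.4 equiv), 2,6-lutidine, CH2Cl2, 0 °C to rt
Reagents that add atoms: tert-butyldimethylsilyl trifluoromethanesulfonate, CC(C)(C)[Si](C)(C)OS(=O)(=O)C(F)(F)F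
Why: Standard O-silylation with a silyl triflate and a hindered base caps both secondary hydroxyls without touching the esters or the two stereocentres and gives ethers that tolerate the hydride, Grignard and amide-base steps ahead.

Step 2
Reactants: 2 dimethyl (2S,3S)-2,3-bis(tert-butyldimethylsilyloxy)butanedioate
Product: 4 1-tert-butyl 6-methyl (2E,4R,5S)-4,5-bis(tert-butyldimethylsilyloxy)hex-2-enedioate, via aldehyde ester 3 (not isolated)
Conditions: iBu2AlH (1.05 equiv), toluene, −78 °C; MeOH; then Ph3P=CHCO2tBu, −78 °C to rt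
Reagents that add atoms: tert-butyl (triphenylphosphoranylidene)acetate, CC(C)(C)OC(=O)C=P(c1ccccc1)(c1ccccc1)c1ccccc1
Why: One equivalent of hydride stops at the chelated aluminium hemiacetal of one of the two homotopic esters, and the aldehyde released from it is trapped at once by the stabilised ylide (Wittig olefination) before it can epimerise, which adds C1 and C7 as an enoate whose geometry does not matter because the double bond is hydrogenated next.

Step 3
Reactants: 4 1-tert-butyl 6-methyl (2E,4R,5S)-4,5-bis(tert-butyldimethylsilyloxy)hex-2-enedioate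
Product: 5 6-tert-butyl 1-methyl (2S,3R)-2,3-bis(tert-butyldimethylsilyloxy)hexanedioate
Conditions: H2 (1 atm), 10% Pd/C, EtOAc, rt
Reagents that add atoms: none
Why: Heterogeneous catalytic hydrogenation saturates the conjugated double bond to give the C6–C1–C7 arm, while silyl ethers and both esters are inert in ethyl acetate.

Step 4
Reactants: 5 6-tert-butyl 1-methyl (2S,3R)-2,3-bis(tert-butyldimethylsilyloxy)hexanedioate
Product: 7 tert-butyl (4R,5S)-4,5-bis(tert-butyldimethylsilyloxy)-6-oxoheptanoate, via Weinreb amide 6 (not isolated)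
Conditions: MeNH(OMe)·HCl, iPrMgCl, THF, −20 to 0 °C; then MeMgBr, 0 °C; aq. NH4Cl
Reagents that add atoms: methylmagnesium bromide, C[Mg]Br
Why: The magnesium amide of N,O-dimethylhydroxylamine attacks only the α-oxygenated methyl ester (the tert-butyl ester is inert), and the resulting N-methoxy-N-methylamide takes up one methyl Grignard as a stable chelate that gives the methyl ketone on work-up (Weinreb ketone synthesis) without disturbing C4 or C5.

Step 5
Reactants: 7 tert-butyl (4R,5S)-4,5-bis(tert-butyldimethylsilyloxy)-6-oxoheptanoate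
Product: 9 tert-butyl (4S,5R)-4,5-bis(tert-butyldimethylsilyloxy)-3-oxocyclohexane-1-carboxylate (C1 epimers), via dilithium bis-enolate 8 (not isolated)
Conditions: LiN(iPr)2 (2.2 equiv), THF, −78 °C; then Fe(acac)3 (2.2 equiv), −78 °C to rt, 0.01 M
Reagents that add atoms: none
Why: Two equivalents of lithium amide remove a proton from the ketone methyl group (C2, the kinetic site) and from the ester α-methylene (C1); trivalent iron then takes one electron from an enolate to give an α-carbonyl radical that is captured by the second, tethered enolate, and loss of a second electron to another Fe(acac)3 leaves the C7(=O)–C1–C2–C3(=O) 1,4-dicarbonyl unit. The closest known reaction type is the oxidative coupling of two lithium enolates with iron or copper oxidants, which is established intramolecularly between ketone and ester enolates. The six-membered ring closes by C1–C2 bond formation, exo with respect to the ester enolate double bond C1=C7 and endo with respect to the ketone enolate double bond C2=C3. The only new stereocentre, C1, is uncontrolled and need not be controlled, because it becomes trigonal in step 6, while C4 and C5 lie outside both enolates. The step needs carbon–carbon over carbon–oxygen coupling and ring closure over dimerisation, which the carbon termini, the four-atom tether and high dilution should provide, and it needs enolisation away from C4, which kinetic deprotonation at −78 °C next to the bulky C4 silyl ether secures so that the C5 silyloxy group is not expelled.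

Step 6
Reactants: 9 tert-butyl (4S,5R)-4,5-bis(tert-butyldimethylsilyloxy)-3-oxocyclohexane-1-carboxylate
Product: 13 tert-butyl (4S,5R)-4,5-bis(tert-butyldimethylsilyloxy)-3-oxocyclohex-1-ene-1-carboxylate, via lithium enolate 10 (not isolated), via phenylselanyl ketone 11 (not isolated), via selenoxide 12 (not isolated)
Conditions: LiN(iPr)2 (1.1 equiv), THF, −78 °C; PhSeBr; then 30% H2O2, pyridine, CH2Cl2, 0 °C to rt
Reagents that add atoms: none
Why: Kinetic deprotonation takes the C2 methylene in preference to the silyloxy-substituted C4 methine, selenenylation follows at C2, and the selenoxide can eliminate syn only towards the C1 hydrogen (selenoxide elimination), which gives the C1=C2 enone and erases the C1 stereocentre.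

Step 7
Reactants: 13 tert-butyl (4S,5R)-4,5-bis(tert-butyldimethylsilyloxy)-3-oxocyclohex-1-ene-1-carboxylate
Product: 14 tert-butyl (3R,4R,5R)-4,5-bis(tert-butyldimethylsilyloxy)-3-hydroxycyclohex-1-ene-1-carboxylate
Conditions: NaBH4, CeCl3·7H2O, MeOH, −78 °C
Reagents that add atoms: none
Why: Luche reduction gives clean 1,2-reduction of the enone, and because the two bulky trans silyl ethers should prefer the diaxial half-chair, hydride is expected to enter anti to the pseudoaxial C4–O bond and place the new C3 hydroxyl cis to O4, the shikimate configuration.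

Step 8
Reactants: 14 tert-butyl (3R,4R,5R)-4,5-bis(tert-butyldimethylsilyloxy)-3-hydroxycyclohex-1-ene-1-carboxylate
Product: 16 methyl 3,4-O-isopropylidene-shikimate [methyl (3aR,7R,7aS)-7-hydroxy-2,2-dimethyl-3a,6,7,7a-tetrahydro-1,3-benzodioxole-5-carboxylate], via methyl shikimate 15 (not isolated)
Conditions: HCl (3 M in MeOH), 55 °C; evaporate; then Me2C(OMe)2, camphorsulfonic acid (cat.), acetone, rt
Reagents that add atoms: methanol, CO; 2,2-dimethoxypropane, COC(C)(C)OC
Why: Methanolic acid cleaves both silyl ethers and exchanges the tert-butyl ester for the methyl ester (acidolysis followed by Fischer esterification), and the resulting triol forms a five-membered acetonide only across the cis-3,4-diol, which leaves O5 as the single free hydroxyl.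

Step 9
Reactants: 16 methyl 3,4-O-isopropylidene-shikimate; 17 (S)-3-methylpentanoic acid
Product: 18 methyl 3,4-O-isopropylidene-5-O-[(3S)-3-methylpentanoyl]shikimate
Conditions: EDC·HCl, DMAP (cat.), CH2Cl2, 0 °C to rt
Reagents that add atoms: none
Why: Steglich esterification acylates the only free hydroxyl, O5, and the stereocentre of the acid is safe because it is β to the carbonyl and cannot enolise.

Step 10
Reactants: 18 methyl 3,4-O-isopropylidene-5-O-[(3S)-3-methylpentanoyl]shikimate
Product: 19 methyl 5-O-[(3S)-3-methylpentanoyl]shikimate [(3R,4R,5R)-3,4-diol]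
Conditions: CF3CO2H/H2O (9:1), CH2Cl2, 0 °C
Reagents that add atoms: none
Why: Brief acid hydrolysis of the allylic acetonide frees the cis-3,4-diol under conditions too mild for ester cleavage or acyl migration.

Step 11
Reactants: 19 methyl 5-O-[(3S)-3-methylpentanoyl]shikimate
Product: 21 methyl 3-O-acetyl-5-O-[(3S)-3-methylpentanoyl]shikimate, via cyclic orthoacetate 20 (not isolated)
Conditions: MeC(OMe)3, camphorsulfonic acid (cat.), CH2Cl2, rt; then 80% aq. AcOH, rt
Reagents that add atoms: trimethyl orthoacetate, CC(OC)(OC)OC; water, O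
Why: The cis-diol forms a cyclic orthoester whose mild hydrolysis opens kinetically to the axial ester, here the pseudoaxial allylic O3, so the acetate lands on O3 and the equatorial O4 hydroxyl stays free (regioselective orthoester opening).

Step 12
Reactants: 21 methyl 3-O-acetyl-5-O-[(3S)-3-methylpentanoyl]shikimate; 22 (R)-2-methylbutanoic acid
Product: 23 methyl (3R,4S,5R)-3-acetoxy-4-{[(2R)-2-methylbutanoyl]oxy}-5-{[(3S)-3-methylpentanoyl]oxy}cyclohex-1-ene-1-carboxylate (target)
Conditions: EDC·HCl, DMAP (0.2 equiv), CH2Cl2, 0 °C to rt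
Reagents that add atoms: none
Why: Steglich esterification of the last free hydroxyl, O4, completes the triester, and low temperature with substoichiometric DMAP should keep the α-stereocentre of the acid and the neighbouring acetate in place.

Compound list

1 | dimethyl D-tartrate, (2S,3S) | COC(=O)[C@@H](O)[C@H](O)C(=O)OC | starting material
2 | dimethyl (2S,3S)-2,3-bis(tert-butyldimethylsilyloxy)butanedioate | COC(=O)[C@@H](O[Si](C)(C)C(C)(C)C)[C@H](O[Si](C)(C)C(C)(C)C)C(=O)OC | intermediate
3 | methyl (2S,3S)-2,3-bis(tert-butyldimethylsilyloxy)-4-oxobutanoate | COC(=O)[C@@H](O[Si](C)(C)C(C)(C)C)[C@H](O[Si](C)(C)C(C)(C)C)C=O | intermediate (not isolated)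
4 | 1-tert-butyl 6-methyl (2E,4R,5S)-4,5-bis(tert-butyldimethylsilyloxy)hex-2-enedioate | CC(C)(C)OC(=O)/C=C/[C@@H](O[Si](C)(C)C(C)(C)C)[C@H](O[Si](C)(C)C(C)(C)C)C(=O)OC | intermediate
5 | 6-tert-butyl 1-methyl (2S,3R)-2,3-bis(tert-butyldimethylsilyloxy)hexanedioate | CC(C)(C)OC(=O)CC[C@@H](O[Si](C)(C)C(C)(C)C)[C@H](O[Si](C)(C)C(C)(C)C)C(=O)OC | intermediate
6 | tert-butyl (4R,5S)-4,5-bis(tert-butyldimethylsilyloxy)-6-[methoxy(methyl)amino]-6-oxohexanoate | CC(C)(C)OC(=O)CC[C@@H](O[Si](C)(C)C(C)(C)C)[C@H](O[Si](C)(C)C(C)(C)C)C(=O)N(C)OC | intermediate (not isolated)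
7 | tert-butyl (4R,5S)-4,5-bis(tert-butyldimethylsilyloxy)-6-oxoheptanoate | CC(C)(C)OC(=O)CC[C@@H](O[Si](C)(C)C(C)(C)C)[C@H](O[Si](C)(C)C(C)(C)C)C(C)=O | intermediate
8 | dilithium bis-enolate of 7 (C1 ester enolate, C2 ketone enolate) | [Li+].[Li+].CC(C)(C)OC([O-])=CC[C@@H](O[Si](C)(C)C(C)(C)C)[C@H](O[Si](C)(C)C(C)(C)C)C([O-])=C | intermediate (not isolated)
9 | tert-butyl (4S,5R)-4,5-bis(tert-butyldimethylsilyloxy)-3-oxocyclohexane-1-carboxylate, C1 epimers | CC(C)(C)[Si](C)(C)O[C@@H]1CC(C(=O)OC(C)(C)C)CC(=O)[C@H]1O[Si](C)(C)C(C)(C)C | intermediate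
10 | lithium C2–C3 enolate of 9 | [Li+].CC(C)(C)[Si](C)(C)O[C@@H]1CC(C(=O)OC(C)(C)C)C=C([O-])[C@H]1O[Si](C)(C)C(C)(C)C | intermediate (not isolated)
11 | tert-butyl (4S,5R)-4,5-bis(tert-butyldimethylsilyloxy)-3-oxo-2-(phenylselanyl)cyclohexane-1-carboxylate, diastereomers at C1 and C2 | CC(C)(C)[Si](C)(C)O[C@@H]1CC(C(=O)OC(C)(C)C)C([Se]c2ccccc2)C(=O)[C@H]1O[Si](C)(C)C(C)(C)C | intermediate (not isolated)
12 | selenoxide of 11 | CC(C)(C)[Si](C)(C)O[C@@H]1CC(C(=O)OC(C)(C)C)C([Se](=O)c2ccccc2)C(=O)[C@H]1O[Si](C)(C)C(C)(C)C | intermediate (not isolated)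
13 | tert-butyl (4S,5R)-4,5-bis(tert-butyldimethylsilyloxy)-3-oxocyclohex-1-ene-1-carboxylate | CC(C)(C)[Si](C)(C)O[C@@H]1CC(C(=O)OC(C)(C)C)=CC(=O)[C@H]1O[Si](C)(C)C(C)(C)C | intermediate
14 | tert-butyl (3R,4R,5R)-4,5-bis(tert-butyldimethylsilyloxy)-3-hydroxycyclohex-1-ene-1-carboxylate | CC(C)(C)[Si](C)(C)O[C@@H]1CC(C(=O)OC(C)(C)C)=C[C@@H](O)[C@H]1O[Si](C)(C)C(C)(C)C | intermediate
15 | methyl shikimate, methyl (3R,4S,5R)-3,4,5-trihydroxycyclohex-1-ene-1-carboxylate | O[C@@H]1CC(C(=O)OC)=C[C@@H](O)[C@H]1O | intermediate (not isolated)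
16 | methyl 3,4-O-isopropylidene-shikimate, methyl (3aR,7R,7aS)-7-hydroxy-2,2-dimethyl-3a,6,7,7a-tetrahydro-1,3-benzodioxole-5-carboxylate | O[C@@H]1CC(C(=O)OC)=C[C@H]2OC(C)(C)O[C@@H]12 | intermediate
17 | (S)-3-methylpentanoic acid | CC[C@H](C)CC(=O)O | starting material
18 | methyl 3,4-O-isopropylidene-5-O-[(3S)-3-methylpentanoyl]shikimate | CC[C@H](C)CC(=O)O[C@@H]1CC(C(=O)OC)=C[C@H]2OC(C)(C)O[C@@H]12 | intermediate
19 | methyl 5-O-[(3S)-3-methylpentanoyl]shikimate, (3R,4R,5R)-3,4-diol | CC[C@H](C)CC(=O)O[C@@H]1CC(C(=O)OC)=C[C@@H](O)[C@H]1O | intermediate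
20 | methyl 3,4-O-(1-methoxyethylidene)-5-O-[(3S)-3-methylpentanoyl]shikimate, epimers at the orthoester carbon | CC[C@H](C)CC(=O)O[C@@H]1CC(C(=O)OC)=C[C@H]2OC(C)(OC)O[C@@H]12 | intermediate (not isolated)
21 | methyl 3-O-acetyl-5-O-[(3S)-3-methylpentanoyl]shikimate, (3R,4S,5R), free 4-OH | CC[C@H](C)CC(=O)O[C@@H]1CC(C(=O)OC)=C[C@@H](OC(C)=O)[C@H]1O | intermediate
22 | (R)-2-methylbutanoic acid | CC[C@@H](C)C(=O)O | starting material
23 | methyl (3R,4S,5R)-3-acetoxy-4-{[(2R)-2-methylbutanoyl]oxy}-5-{[(3S)-3-methylpentanoyl]oxy}cyclohex-1-ene-1-carboxylate | CC[C@H](C)CC(=O)O[C@@H]1CC(C(=O)OC)=C[C@@H](OC(C)=O)[C@H]1OC(=O)[C@H](C)CC | target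

Total step count: 12
Longest linear sequence: 12 steps (1 to 23); acids 17 and 22 enter directly in steps 9 and 12.

Steps most likely to fail

Step 5 (oxidative ring closure). The bis-enolate may be consumed by intermolecular coupling, by carbon–oxygen coupling, or by proton transfer that moves the ketone enolate to C4 and expels the C5 silyloxy group. The fallback sets out from 7 and returns at 9, and makes the same bond from neutral enol silanes. Compound 7 would be treated with LiN(iPr)2 (2.2 equiv) and Me3SiCl at −78 °C to give (4R,5S)-1-tert-butoxy-4,5-bis(tert-butyldimethylsilyloxy)-1,6-bis(trimethylsilyloxy)hepta-1,6-diene F1. This would be oxidised with (NH4)2Ce(NO3)6 (tetravalent cerium) and NaHCO3 in MeCN at −10 °C. One-electron oxidation of the electron-rich ketene acetal and capture of the radical cation by the tethered enol ether is a known intramolecular oxidative coupling of silyl enol ethers and should give 9 after loss of both trimethylsilyl groups.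

Step 7 (C3 reduction). Hydride delivery may be poorly face-selective, or may favour the face that places the C3 hydroxyl trans to O4 if the diequatorial half-chair reacts. The fallback sets out from 13 and returns at 14. The same Luche conditions would then furnish the epimer, tert-butyl (3S,4R,5R)-4,5-bis(tert-butyldimethylsilyloxy)-3-hydroxycyclohex-1-ene-1-carboxylate F2. Mitsunobu reaction of F2 with 4-nitrobenzoic acid, PPh3 and diisopropyl azodicarboxylate in toluene at 0 °C should give, with inversion at C3, tert-butyl (3R,4R,5R)-4,5-bis(tert-butyldimethylsilyloxy)-3-[(4-nitrobenzoyl)oxy]cyclohex-1-ene-1-carboxylate F3. Methanolysis with K2CO3 in MeOH at 0 °C then removes the nitrobenzoate and leads to 14.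

Step 6 (dehydrogenation). Enolate equilibration towards C4 with β-elimination and aromatisation, or over-oxidation of the enone during the peroxide stage, may erode the sequence. The fallback sets out from 9 and returns at 13. Compound 9 would be deprotonated with LiN(iPr)2 in the presence of Me3SiCl (internal quench, THF, −78 °C) to trap the kinetic enolate as tert-butyl (4S,5R)-4,5-bis(tert-butyldimethylsilyloxy)-3-(trimethylsilyloxy)cyclohex-2-ene-1-carboxylate F4. Treatment with Pd(OAc)2 (divalent palladium) in MeCN at rt (Saegusa–Ito oxidation) then dehydrogenates by β-hydride elimination under neutral conditions and gives 13.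

Further compounds

F1 | step 5 | (4R,5S)-1-tert-butoxy-4,5-bis(tert-butyldimethylsilyloxy)-1,6-bis(trimethylsilyloxy)hepta-1,6-diene | CC(C)(C)OC(O[Si](C)(C)C)=CC[C@@H](O[Si](C)(C)C(C)(C)C)[C@H](O[Si](C)(C)C(C)(C)C)C(O[Si](C)(C)C)=C
F2 | step 7 | tert-butyl (3S,4R,5R)-4,5-bis(tert-butyldimethylsilyloxy)-3-hydroxycyclohex-1-ene-1-carboxylate | CC(C)(C)[Si](C)(C)O[C@@H]1CC(C(=O)OC(C)(C)C)=C[C@H](O)[C@H]1O[Si](C)(C)C(C)(C)C
F3 | step 7 | tert-butyl (3R,4R,5R)-4,5-bis(tert-butyldimethylsilyloxy)-3-[(4-nitrobenzoyl)oxy]cyclohex-1-ene-1-carboxylate | CC(C)(C)[Si](C)(C)O[C@@H]1CC(C(=O)OC(C)(C)C)=C[C@@H](OC(=O)c2ccc(cc2)[N+](=O)[O-])[C@H]1O[Si](C)(C)C(C)(C)C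
F4 | step 6 | tert-butyl (4S,5R)-4,5-bis(tert-butyldimethylsilyloxy)-3-(trimethylsilyloxy)cyclohex-2-ene-1-carboxylate, C1 epimers | CC(C)(C)[Si](C)(C)O[C@@H]1CC(C(=O)OC(C)(C)C)C=C(O[Si](C)(C)C)[C@H]1O[Si](C)(C)C(C)(C)C
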